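A direct plan would uncover only the 7-OH of kaempferol by a relay of acetyl, methoxymethyl and benzyl groups to give 3,5,4'-tri-O-benzylkaempferol A1, would join its C8 to C2 of the 2-aroyl-3-hydroxybenzofuran A2 by an oxidative cross-dehydrogenative coupling, would let O7 close the ring to the hexa-O-benzyl spiro hemiketal A3, and would finish by hydrogenolysis of A3. Its weakest step would be that oxidative C8–C2 coupling: neither partner type is known in it, C8 would have to win over C6 and over O-attack, and the enantiocontrol would be untested. The protecting-group relay of five steps would add length without adding complexity.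

The spiro carbon is both C2 of the benzofuran-3-one and C9' of the furochromene, and O1 and C3 of the benzofuranone sit ortho on one arene. The route therefore disconnects C2–C3: the flat, achiral 9-aryloxyfurochromenone 9, which carries a formyl group ortho to the ether oxygen, would undergo an enantioselective carbene-catalysed hydroacylation across the aromatic furan bond C8'=C9', closing the benzofuranone last and setting the quaternary centre in one redox-neutral operation. The furan is built beforehand by Sonogashira coupling and iodocyclisation, in which the 7-O-benzyl group leaves, so neither an oxidative cross-coupling nor a protecting-group relay is needed.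

Key step: step 6

Remark: the hemiketal carbon C8' is taken to be configurationally mobile by ring–chain tautomerism, so only the spiro carbon has to be set by the route; the (8'R) arrangement of the target (hemiketal OH cis to the C3 carbonyl) is assumed to be the thermodynamic one.

Step 1
Reactants: 1 kaempferol
Product: 2 3,5,7-tris(benzyloxy)-2-[4-(benzyloxy)phenyl]-4H-chromen-4-one (tetra-O-benzylkaempferol)
Conditions: BnBr (6 equiv), K2CO3 (8 equiv), n-Bu4NI (cat.), DMF, 80 °C
Reagents that add atoms: benzyl bromide, BrCc1ccccc1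
Why: Fourfold Williamson etherification; the hydrogen-bonded 5-OH should react only in warm DMF with excess halide and iodide catalysis, and no stereocentre is involved.

Step 2
Reactants: 2 tetra-O-benzylkaempferol
Product: 3 3,5,7-tris(benzyloxy)-2-[4-(benzyloxy)phenyl]-8-iodo-4H-chromen-4-one
Conditions: N-iodosuccinimide (1.05 equiv), CF3CO2H (0.2 equiv), MeCN/CH2Cl2, 0 °C → rt, dark
Reagents that add atoms: N-iodosuccinimide, O=C1CCC(=O)N1I
Why: Electrophilic aromatic iodination of a 5,7-dialkoxyflavone should take place at C8, which is activated by O7 and the ring oxygen O1 (both ortho) and by O5 (para) and is flanked by only one benzyloxy group, whereas C6 lies between two; ring B, deactivated by the enone, and the benzyl groups should not react.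

Step 3
Reactants: 3 8-iodo-tetra-O-benzylkaempferol; 4 1-(benzyloxy)-4-ethynylbenzene
Product: 6 3,5-bis(benzyloxy)-2,8-bis[4-(benzyloxy)phenyl]-9-iodo-4H-furo[2,3-h]chromen-4-one, via 8-(arylethynyl)flavone 5 (not isolated)
Conditions: 4 (1.3 equiv), PdCl2(PPh3)2 (5 mol %), CuI (10 mol %), Et3N, DMF, 60 °C; filter through silica, evaporate; I2 (2 equiv), CH2Cl2, rt
Reagents that add atoms: iodine, II
Why: Sonogashira coupling followed by Larock iodocyclisation of the o-alkynylaryl benzyl ether: iodonium activation, 5-endo-dig attack of O7 on the alkyne carbon that bears the aryl group and SN2 loss of the O-benzyl group to iodide should close the furan, unmask only O7 and leave iodine on C9, the carbon that must later carry oxygen.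

Step 4
Reactants: 7 2,4,6-trihydroxybenzaldehyde
Product: 8 2,4-bis(benzyloxy)-6-hydroxybenzaldehyde
Conditions: BnBr (2.05 equiv), K2CO3 (2.2 equiv), DMF, 0 °C → rt
Reagents that add atoms: benzyl bromide, BrCc1ccccc1
Why: Williamson etherification should stop after two alkylations because the remaining ortho hydroxyl group is locked in a hydrogen bond to the formyl group.

Step 5
Reactants: 6 9-iodofurochromenone; 8 2,4-bis(benzyloxy)-6-hydroxybenzaldehyde
Product: 9 2,4-bis(benzyloxy)-6-({3,5-bis(benzyloxy)-2,8-bis[4-(benzyloxy)phenyl]-4-oxo-4H-furo[2,3-h]chromen-9-yl}oxy)benzaldehyde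
Conditions: CuI (20 mol %), picolinic acid (40 mol %), K3PO4 (2 equiv), DMSO, 90 °C, Ar
Reagents that add atoms: none
Why: Ullmann-type diaryl ether synthesis, in which the picolinate-bound monovalent copper phenoxide should couple with the heteroaryl iodide at C9; the phenol has only one ortho substituent, and the formyl group, the chromone and the benzyl ethers are inert to K3PO4 in DMSO.

Step 6
Reactants: 9 9-(2-formylaryloxy)furochromenone
Product: 10 (2R,8'R)-3',4,5',6-tetrakis(benzyloxy)-2',8'-bis[4-(benzyloxy)phenyl]-8'H-spiro[1-benzofuran-2,9'-furo[2,3-h]chromene]-3,4'-dione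
Conditions: (5aS,10bR)-2-mesityl-5a,10b-dihydro-4H,6H-indeno[2,1-b][1,2,4]triazolo[4,3-d][1,4]oxazin-2-ium tetrafluoroborate (20 mol %), DBU (20 mol %), 1,4-dioxane, 80 °C, Ar
Reagents that add atoms: none
Why: Proposed new method: the triazolylidene adds to the formyl group to give the Breslow intermediate, whose nucleophilic carbon bonds to C9 of the furochromenone while its O–H proton passes to C8 in a concerted, asynchronous (Conia-ene-like) five-centre transition state, the positive charge that develops at C9 being stabilised by the aryloxy oxygen, and collapse of the adduct releases the carbene. The closest known reaction type is the carbene-catalysed enantioselective intramolecular hydroacylation of unactivated alkenes and its dearomatising form on benzofurans that carry the salicylaldehyde tether on C3 through a CH2O link; new here are the tetrasubstituted 2-aryl-3-aryloxyfuran double bond, the direct oxygen link and the five-membered ring. The one ring closed is the benzofuran-3(2H)-one, by 5-exo-trig attack on C9 of the C8=C9 bond. The spiro carbon is set in the C–C bond-forming event, in which the indane-fused triazolylidene should leave one face of the flat furochromenone open to the Breslow carbon (which enantiomer of the salt gives the configuration drawn would be fixed in a first run), and C8 receives its hydrogen on the same face, cis to the new carbonyl carbon, a centre that is erased in step 7. The step needs C9 over C8 attack, hydroacylation over benzoin-type dimerisation and a gain that outweighs the loss of furan aromaticity: only C9 lies within reach of a five-membered transition state, the di-ortho-substituted electron-rich aldehyde should not dimerise, and the exothermic change of aldehyde to ketone pays for the dearomatisation.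

Step 7
Reactants: 10 spiro ketone with C8'–H
Product: 11 (2S)-3',4,5',6,8'-pentakis(benzyloxy)-2',8'-bis[4-(benzyloxy)phenyl]-8'H-spiro[1-benzofuran-2,9'-furo[2,3-h]chromene]-3,4'-dione (mixed benzyl ketal, both epimers at C8')
Conditions: DDQ (1.5 equiv), BnOH (5 equiv), 4 Å molecular sieves, CH2Cl2, 0 °C → rt, dark
Reagents that add atoms: benzyl alcohol, OCc1ccccc1
Why: DDQ should abstract hydride from C8'–H, which is benzylic to the 4-benzyloxyphenyl group and α to the ring oxygen (the C–H type oxidised in the cleavage of p-alkoxybenzyl ethers), and benzyl alcohol captures the oxocarbenium ion as the mixed ketal; the neighbouring quaternary carbon cannot lose a proton, so no benzofuran forms, the configuration at C8' is of no consequence, and the spiro descriptor changes from R to S only because the priorities change.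

Step 8
Reactants: 11 hepta-O-benzyl spiro ketal
Product: 12 (2S,8'R)-3',4,5',6,8'-pentahydroxy-2',8'-bis(4-hydroxyphenyl)-8'H-spiro[1-benzofuran-2,9'-furo[2,3-h]chromene]-3,4'-dione (target)
Conditions: H2 (1 atm), 10% Pd/C, THF/EtOAc, rt
Reagents that add atoms: none
Why: Catalytic hydrogenolysis should cleave the six aryl benzyl ethers and the O-benzyl bond of the ketal under neutral conditions; the quaternary spiro carbon is untouched, and the freed hemiketal should settle by ring–chain tautomerism as the (8'R)-epimer, with OH cis to the C3 carbonyl (O–H···O=C hydrogen bond) and the aryl group on the side of the ring oxygen.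

**Compound list**
1 | kaempferol | Oc1cc(O)c2c(=O)c(O)c(-c3ccc(O)cc3)oc2c1 | starting material
2 | 3,5,7-tris(benzyloxy)-2-[4-(benzyloxy)phenyl]-4H-chromen-4-one | O=c1c(OCc2ccccc2)c(-c2ccc(OCc3ccccc3)cc2)oc2cc(OCc3ccccc3)cc(OCc3ccccc3)c12 | intermediate
3 | 3,5,7-tris(benzyloxy)-2-[4-(benzyloxy)phenyl]-8-iodo-4H-chromen-4-one | O=c1c(OCc2ccccc2)c(-c2ccc(OCc3ccccc3)cc2)oc2c(I)c(OCc3ccccc3)cc(OCc3ccccc3)c12 | intermediate
4 | 1-(benzyloxy)-4-ethynylbenzene | C#Cc1ccc(OCc2ccccc2)cc1 | starting material
5 | 3,5,7-tris(benzyloxy)-2-[4-(benzyloxy)phenyl]-8-{[4-(benzyloxy)phenyl]ethynyl}-4H-chromen-4-one (not isolated) | O=c1c(OCc2ccccc2)c(-c2ccc(OCc3ccccc3)cc2)oc2c(C#Cc3ccc(OCc4ccccc4)cc3)c(OCc3ccccc3)cc(OCc3ccccc3)c12 | intermediate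
6 | 3,5-bis(benzyloxy)-2,8-bis[4-(benzyloxy)phenyl]-9-iodo-4H-furo[2,3-h]chromen-4-one | O=c1c(OCc2ccccc2)c(-c2ccc(OCc3ccccc3)cc2)oc2c3c(I)c(-c4ccc(OCc5ccccc5)cc4)oc3cc(OCc3ccccc3)c12 | intermediate
7 | 2,4,6-trihydroxybenzaldehyde | O=Cc1c(O)cc(O)cc1O | starting material
8 | 2,4-bis(benzyloxy)-6-hydroxybenzaldehyde | O=Cc1c(O)cc(OCc2ccccc2)cc1OCc1ccccc1 | intermediate
9 | 2,4-bis(benzyloxy)-6-({3,5-bis(benzyloxy)-2,8-bis[4-(benzyloxy)phenyl]-4-oxo-4H-furo[2,3-h]chromen-9-yl}oxy)benzaldehyde | O=Cc1c(Oc2c(-c3ccc(OCc4ccccc4)cc3)oc3cc(OCc4ccccc4)c4c(=O)c(OCc5ccccc5)c(-c5ccc(OCc6ccccc6)cc5)oc4c23)cc(OCc2ccccc2)cc1OCc1ccccc1 | intermediate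
10 | (2R,8'R)-3',4,5',6-tetrakis(benzyloxy)-2',8'-bis[4-(benzyloxy)phenyl]-8'H-spiro[1-benzofuran-2,9'-furo[2,3-h]chromene]-3,4'-dione (8'-H cis to the C3 carbonyl carbon) | O=C1c2c(OCc3ccccc3)cc(OCc3ccccc3)cc2O[C@@]12c1c(cc(OCc3ccccc3)c3c(=O)c(OCc4ccccc4)c(-c4ccc(OCc5ccccc5)cc4)oc13)O[C@@H]2c1ccc(OCc2ccccc2)cc1 | intermediate
11 | (2S)-3',4,5',6,8'-pentakis(benzyloxy)-2',8'-bis[4-(benzyloxy)phenyl]-8'H-spiro[1-benzofuran-2,9'-furo[2,3-h]chromene]-3,4'-dione (both epimers at the ketal carbon C8') | O=C1c2c(OCc3ccccc3)cc(OCc3ccccc3)cc2O[C@@]12c1c(cc(OCc3ccccc3)c3c(=O)c(OCc4ccccc4)c(-c4ccc(OCc5ccccc5)cc4)oc13)OC2(OCc1ccccc1)c1ccc(OCc2ccccc2)cc1 | intermediate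
12 | (2S,8'R)-3',4,5',6,8'-pentahydroxy-2',8'-bis(4-hydroxyphenyl)-8'H-spiro[1-benzofuran-2,9'-furo[2,3-h]chromene]-3,4'-dione | O=C1c2c(O)cc(O)cc2O[C@@]12c1c(cc(O)c3c(=O)c(O)c(-c4ccc(O)cc4)oc13)O[C@]2(O)c1ccc(O)cc1 | target

Total step count: 8. Longest linear sequence: 7 steps (steps 1, 2, 3, 5, 6, 7 and 8).

Steps most likely to fail:

Step 6. The carbene may not turn over at the tetrasubstituted aromatic C8=C9 bond (the Breslow intermediate reverts or is oxidised instead of adding), or the face selection may be poor. The fallback uses known chemistry and sets out from 9. Pinnick oxidation (NaClO2, NaH2PO4, 2-methyl-2-butene, t-BuOH/THF/H2O) would give 2,4-bis(benzyloxy)-6-(furochromen-9-yloxy)benzoic acid F1. Its mixed anhydride (TFAA, CH2Cl2, 0 °C) would acylate C9, the position at which 2-arylbenzofurans undergo Friedel–Crafts acylation. Addition of BnOH and 2,6-lutidine would capture the C8 cation and give the racemic benzyl ketal F2 without a separate oxidation. Hydrogenolysis as in step 8 would give the racemic target F3, and preparative HPLC on a chiral stationary phase would separate 12 from its mirror image, the (2R,8'S)-enantiomer F4. The fallback comes back to the route at 12.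

Step 5. The C–O coupling may stall at the hindered C9, with protodeiodination of 6 taking over, because the hydrogen-bonded, formyl-deactivated phenol is a poor nucleophile. The fallback sets out from 6 and changes the order of events. The unhindered 3,5-bis(benzyloxy)phenol would be coupled under the same copper catalysis to give 3,5-bis(benzyloxy)-9-[3,5-bis(benzyloxy)phenoxy]-2,8-bis[4-(benzyloxy)phenyl]-4H-furo[2,3-h]chromen-4-one F5. Vilsmeier–Haack formylation (POCl3, DMF, 0 °C → rt, then aq NaOAc) would then introduce the aldehyde at one of the two equivalent positions ortho to the aryloxy oxygen and para to a benzyloxy group. The isomer formylated between the two benzyloxy groups would be removed by chromatography. The fallback comes back to the route at 9.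

Step 7. Hydride transfer to DDQ may be too slow at this hindered C–H bond next to the acylated quaternary carbon. A long-lived cation may also fragment by loss of the acylium ion with rearomatisation of the furan, which would erode the enantiomeric purity as well. The fallback sets out from 10 and replaces hydride abstraction by electron transfer. Anodic (Shono-type) benzylic oxidation through the radical cation of the 4-benzyloxyphenyl ring (constant current, graphite anode, Et4NOTs, MeCN/BnOH, 2,6-lutidine, rt) would form the cation in the presence of a large excess of benzyl alcohol and give the ketal directly. It makes no new compound and comes back to the route at 11.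

Further compounds
F1 | step 6 | 2,4-bis(benzyloxy)-6-({3,5-bis(benzyloxy)-2,8-bis[4-(benzyloxy)phenyl]-4-oxo-4H-furo[2,3-h]chromen-9-yl}oxy)benzoic acid | OC(=O)c1c(Oc2c(-c3ccc(OCc4ccccc4)cc3)oc3cc(OCc4ccccc4)c4c(=O)c(OCc5ccccc5)c(-c5ccc(OCc6ccccc6)cc5)oc4c23)cc(OCc2ccccc2)cc1OCc1ccccc1
F2 | step 6 | racemic 3',4,5',6,8'-pentakis(benzyloxy)-2',8'-bis[4-(benzyloxy)phenyl]-8'H-spiro[1-benzofuran-2,9'-furo[2,3-h]chromene]-3,4'-dione (racemate of 11) | O=C1c2c(OCc3ccccc3)cc(OCc3ccccc3)cc2OC12c1c(cc(OCc3ccccc3)c3c(=O)c(OCc4ccccc4)c(-c4ccc(OCc5ccccc5)cc4)oc13)OC2(OCc1ccccc1)c1ccc(OCc2ccccc2)cc1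
F3 | step 6 | racemic (2S*,8'R*)-3',4,5',6,8'-pentahydroxy-2',8'-bis(4-hydroxyphenyl)-8'H-spiro[1-benzofuran-2,9'-furo[2,3-h]chromene]-3,4'-dione (racemate of 12) | O=C1c2c(O)cc(O)cc2OC12c1c(cc(O)c3c(=O)c(O)c(-c4ccc(O)cc4)oc13)OC2(O)c1ccc(O)cc1
F4 | step 6 | (2R,8'S)-3',4,5',6,8'-pentahydroxy-2',8'-bis(4-hydroxyphenyl)-8'H-spiro[1-benzofuran-2,9'-furo[2,3-h]chromene]-3,4'-dione (mirror image of 12) | O=C1c2c(O)cc(O)cc2O[C@]12c1c(cc(O)c3c(=O)c(O)c(-c4ccc(O)cc4)oc13)O[C@@]2(O)c1ccc(O)cc1
F5 | step 5 | 3,5-bis(benzyloxy)-9-[3,5-bis(benzyloxy)phenoxy]-2,8-bis[4-(benzyloxy)phenyl]-4H-furo[2,3-h]chromen-4-one | c1c(Oc2c(-c3ccc(OCc4ccccc4)cc3)oc3cc(OCc4ccccc4)c4c(=O)c(OCc5ccccc5)c(-c5ccc(OCc6ccccc6)cc5)oc4c23)cc(OCc2ccccc2)cc1OCc1ccccc1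
F0 | step 7 | none | none
A1 | direct plan | 3,5,4'-tri-O-benzylkaempferol (free 7-OH) | Oc1cc(OCc2ccccc2)c2c(=O)c(OCc3ccccc3)c(-c3ccc(OCc4ccccc4)cc3)oc2c1
A2 | direct plan | [4,6-bis(benzyloxy)-3-hydroxy-1-benzofuran-2-yl][4-(benzyloxy)phenyl]methanone | O=C(c1ccc(OCc2ccccc2)cc1)c1oc2cc(OCc3ccccc3)cc(OCc3ccccc3)c2c1O
A3 | direct plan | (2S,8'R)-3',4,5',6-tetrakis(benzyloxy)-2',8'-bis[4-(benzyloxy)phenyl]-8'-hydroxy-8'H-spiro[1-benzofuran-2,9'-furo[2,3-h]chromene]-3,4'-dione | O=C1c2c(OCc3ccccc3)cc(OCc3ccccc3)cc2O[C@@]12c1c(cc(OCc5ccccc5)c3c(=O)c(OCc5ccccc5)c(-c4ccc(OCc5ccccc5)cc4)oc13)O[C@]2(O)c1ccc(OCc3ccccc3)cc1
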